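## Analysis of the target

Atom labels: O1, C2, C3, C3a–C7a for the dihydrobenzofuran, C9 for the hydroxymethyl carbon on C3, and C7′–C8′–C9′ for the propanediol chain. Ring A is the aryl on C2, ring B the benzo ring, ring C the aryl on C8′.

- The target 28 is a 2-aryl-3-hydroxymethyl-7-methoxy-2,3-dihydrobenzofuran. At C5 it carries a 1-hydroxy-2-aryl-3-hydroxypropyl chain; rings A and C are both 4-hydroxy-3-methoxyphenyl groups.
- There are four stereocentres in two pairs. C2 (S) and C3 (R) are trans on the five-membered ring. C7′ (S) and C8′ (R) have the syn relationship of an aldol adduct.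
- Ring B separates the two pairs, so neither can pass stereochemical information to the other. Each pair needs its own source of absolute configuration.
- The sensitive sites are the two free phenols, the O1–C2 bond and the C7′ alcohol. The O1–C2 bond is a benzylic aryl ether para to the ring A oxygen: it ionises in acid, can open through a quinone methide in base once the ring A phenol is free, and is open to hydrogenolysis. The C7′ alcohol is benzylic and para to O1, so it also ionises in acid.
- The difficulty is therefore threefold: two phenols and two primary alcohols must be told apart, two independent stereo-pairs must be set, and no acid may meet the C7′ carbinol.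
- The strategy rests on one feature. C2 is benzylic to ring A and para to its oxygen, so a hydroxyl on C2 leaves easily to give a cation that is an O-substituted para-quinone methide of ring A. The phenol oxygen O1 of ring B sits ortho to C3a and can capture it.
- Consequently only C3 has to be set absolutely; C2 then settles trans under thermodynamic control. A direct SN2 closure on the syn aldol-derived diol would give the cis ring, so the ionising pathway is required, not merely convenient.

## Retrosynthetic reasoning

**Protecting groups.** Target 28 is traced back to 27, in which both phenols and the C9 alcohol are silylated. One buffered fluoride treatment removes all three groups. Silyl groups are chosen because the benzylic O1–C2 ether and the C7′ carbinol would not tolerate acid or hydrogenolysis.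

**C7′–C8′ bond.** With C9′ viewed as a reduced acyl carbon, the C7′–C8′ bond of 27 is an aldol bond. Cutting it gives aldehyde 19 and the ring C arylacetyl imide 24, by way of adduct 26 and boron enolate 25. This is the most convergent cut: it splits off ring C with both side-chain stereocentres in one step. Auxiliary 6 sets the syn pair C7′ (S), C8′ (R) by reagent control, which is needed because C2 and C3 are too far away to help or interfere. Cutting C5–C7′ instead would require an aryl nucleophile to add to a racemisation-prone α-aryl aldehyde.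

**C5 formyl group.** Aldehyde 19 goes back to aryllithium 18 and so to bromide 17, the C9 silyl ether of alcohol 16. The bromine is an inert placeholder for the side chain. The side chain must come after the ring closure because its C7′ carbinol would ionise under the acid that closes the ring. The C9 hydroxyl is capped so that it does not quench 18.

**O1–C2 bond (key disconnection).** Dihydrobenzofuran 16 is opened at O1–C2 to the phenolic diol 14. In the forward direction a Lewis acid removes the benzylic hydroxyl, giving cation 15, and the ring B phenol closes the ring. This bond is cut because its formation needs no stereochemical information at C2: the existing C3 centre directs ring A to the trans position. Cutting C2–C3 or C3–C3a would instead require both ring stereocentres to be created under reagent or catalyst control.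

**C2–C3 bond.** Diol 14 is the deallylated form of 13, which is the hydride-cleavage product of aldol adduct 12. Adduct 12 is cut at the future C2–C3 bond into imide 8 (via enolate 11) and the silylated ring A aldehyde 10. Auxiliary 6 fixes the α-carbon, the future C3. The carbinol configuration produced alongside is erased later, so any erosion of syn selectivity is harmless as long as the α-face selectivity holds. The allyl ether keeps the ring B phenol out of enolate and hydride chemistry and comes off without disturbing bromide, silyl ether or benzylic alcohol.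

**Building blocks.**
- Imide 8 comes from acid 5 and auxiliary 6 through anhydride 7.
- Acid 5 is the one-carbon homologue of aldehyde 2 (via enol ether 3 and aldehyde 4), and 2 is the allyl ether of commercial 1.
- Aldehyde 10 is silylated vanillin 9.
- Imide 24 comes from 6 and acid 22 (via anhydride 23), and 22 from homovanillic acid 20 (via silyl ester 21).

## Alternatives that were turned down

**Alternative 1:** Both O1–C2 and C2–C3 are cut, so the heterocycle is assembled in a [4+1] sense.
- Forward step: a carbonate base releases the ortho-quinone methide A3 of ring B from sulfone A2 and deprotonates the chiral benzylsulfonium salt A4 (the enantiomer that gives the (2S,3R) product). The ylide carbon adds to the exocyclic carbon of A3 (the future C3), and the phenoxide then displaces the thiolane to give A1.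
- For it: it is much shorter. A1 is the same structure as 17 and would enter the endgame directly after about four or five steps, against eleven here. On step economy it is clearly stronger.
- Against it: both stereocentres and the absolute sense depend on a stoichiometric chiral sulfide in a stepwise addition–displacement. The face selectivity of ylide addition to planar A3 sets C3 and is hard to predict for an electron-rich para-silyloxybenzyl ylide. A4 itself can lose the sulfide by ionisation. A3, with a CH2OSi group on its exocyclic carbon, can tautomerise by a 1,5-hydrogen shift instead of being trapped.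
- Comparison: the chosen route is longer, but its one absolute stereocentre (C3) comes from a covalently bound auxiliary with a well-established sense, diastereomers can be removed at the stage of 12, and the ring closure needs only thermodynamic diastereocontrol.

**Alternative 2:** The C2–C3 bond is cut.
- Forward step: Rh2(R-PTTL)4, dirhodium tetrakis[N-phthaloyl-(R)-tert-leucinate], or its enantiomer converts diazo ester A6 into a carbene at C3 that inserts into the benzylic C–H bond of the ring A benzyl ether. An amidine base then epimerises C3 to give the trans ester A5. By the CIP rules A5 is (2S,3S), because the ester outranks C2; its spatial arrangement is that of the target.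
- For it: the asymmetric step is catalytic, the C–H bond is doubly activated (benzylic and α to oxygen), and reduction of A5 gives 16, so it joins the same endgame in fewer steps. On catalyst economy and step count it is equal or better.
- Against it: the carbene can instead attack the ether oxygen (oxonium ylide and benzyl shift) or the electron-rich ring A. The enantioselectivity depends on the conformation about an ether oxygen crowded by the C7 methoxy group and the diazo-bearing carbon. Because C3 is epimerised, the whole enantiopurity rests on C2 alone and cannot be improved by separating diastereomers. It also needs the same arylacetic acid homologation of 1 as the chosen route.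
- Comparison: the chosen strategy has the more predictable absolute control (auxiliary at C3, separable diastereomers) and puts C2 under thermodynamic control, where the alternative puts it under kinetic catalyst control.

**Alternative 3:** The C3–C3a bond is cut.
- Forward step: bromine–lithium exchange on aryl ether A8 gives an aryllithium at C3a that opens the adjacent oxirane at its internal carbon with inversion. This closes the dihydrofuran ring and frees the C9 hydroxyl in A7.
- For it: the oxirane stereochemistry comes from catalytic Sharpless chemistry, the closure is stereospecific, and C5 is already a masked aldehyde, so no late formylation is needed. On that last point it is stronger.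
- Against it:
  - A8 requires the hindered 2-bromo-6-methoxyphenol oxygen to be joined, with defined configuration, to a benzylic carbon para to a silyloxy group. That carbon ionises easily, which is the very tendency the chosen route exploits, so a Mitsunobu-type etherification would leak stereochemistry.
  - The aryllithium must choose the more hindered internal oxirane carbon (5-exo) over the terminal one (6-endo, giving a chroman).
  - The acidic C2–H next to oxygen and ring A can quench or rearrange the aryllithium.
- Comparison: the chosen strategy makes the same ring through a closure in which ionisation at C2 is used rather than feared, at the price of two extra steps to install the aldehyde.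

Key step: step 10

Remark on the chemistry: the arylacetyl imides 8 and 24 are assumed to form Z boron enolates and react with the same facial sense as alkyl-substituted imides, the aryl group taking the place of the alkyl group.

## Route

Step 1
Reactants: 1 5-bromo-2-hydroxy-3-methoxybenzaldehyde
Product: 2 2-(allyloxy)-5-bromo-3-methoxybenzaldehyde
Conditions: allyl bromide, K2CO3, DMF, rt
Reagents that add atoms: allyl bromide, C=CCBr
Why: Williamson etherification of the phenoxide; the allyl ether masks the ring B phenol through the ylide, oxidant, enolate and hydride steps and can be removed later without touching the aryl bromide.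

Step 2
Reactants: 2 2-(allyloxy)-5-bromo-3-methoxybenzaldehyde
Product: 3 2-(allyloxy)-5-bromo-1-methoxy-3-(2-methoxyvinyl)benzene (E/Z mixture)
Conditions: Ph3P(CH2OMe)Cl, KOt-Bu, THF, 0 °C to rt
Reagents that add atoms: (methoxymethyl)triphenylphosphonium chloride, COC[P+](c1ccccc1)(c1ccccc1)c1ccccc1.[Cl-]
Why: Wittig methoxymethylenation of the aromatic aldehyde; the E/Z mixture is immaterial because both isomers hydrolyse to the same aldehyde.

Step 3
Reactants: 3 2-(allyloxy)-5-bromo-1-methoxy-3-(2-methoxyvinyl)benzene
Product: 4 2-[2-(allyloxy)-5-bromo-3-methoxyphenyl]acetaldehyde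
Conditions: 2 M aq. HCl, THF, 45 °C
Reagents that add atoms: water, O
Why: Acid hydrolysis of the enol ether (C-protonation, hemiacetal, loss of methanol) completes the one-carbon homologation; the aryl allyl ether and bromide are inert to dilute acid, and 4 should be used crude to avoid self-condensation.

Step 4
Reactants: 4 2-[2-(allyloxy)-5-bromo-3-methoxyphenyl]acetaldehyde
Product: 5 2-[2-(allyloxy)-5-bromo-3-methoxyphenyl]acetic acid
Conditions: NaClO2, NaH2PO4, 2-methyl-2-butene, t-BuOH/H2O, rt
Reagents that add atoms: sodium chlorite, [Na+].[O-]Cl=O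
Why: Pinnick oxidation takes the aldehyde to the acid under mildly acidic conditions; excess 2-methyl-2-butene scavenges hypochlorous acid and so protects the allyl group and the electron-rich ring from chlorination.

Step 5
Reactants: 5 2-[2-(allyloxy)-5-bromo-3-methoxyphenyl]acetic acid; 6 (S)-4-benzyl-2-oxazolidinone
Product: 8 (S)-3-{2-[2-(allyloxy)-5-bromo-3-methoxyphenyl]acetyl}-4-benzyloxazolidin-2-one, via mixed pivalic anhydride 7 (not isolated)
Conditions: PivCl, Et3N, THF, −20 °C; then LiCl, 6, −20 °C to rt
Reagents that add atoms: none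
Why: N-acylation of the oxazolidinone through the mixed anhydride with LiCl activation; attack occurs at the less hindered arylacetyl carbonyl of 7, and no strong base is needed that might enolise the arylacetyl unit.

Step 6
Reactants: 9 vanillin
Product: 10 3-methoxy-4-(triisopropylsilyloxy)benzaldehyde
Conditions: TIPSCl, imidazole, DMF, rt
Reagents that add atoms: triisopropylsilyl chloride, CC(C)[Si](Cl)(C(C)C)C(C)C
Why: Silylation of the phenol; the bulky aryl silyl ether withstands the boron aldol, hydride, amine and BF3 steps, keeps the para oxygen electron-donating for the later ionisation, and is removed by fluoride at the end.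

Step 7
Reactants: 8 (S)-3-{2-[2-(allyloxy)-5-bromo-3-methoxyphenyl]acetyl}-4-benzyloxazolidin-2-one; 10 3-methoxy-4-(triisopropylsilyloxy)benzaldehyde
Product: 12 (S)-3-{(2S,3S)-2-[2-(allyloxy)-5-bromo-3-methoxyphenyl]-3-hydroxy-3-[3-methoxy-4-(triisopropylsilyloxy)phenyl]propanoyl}-4-benzyloxazolidin-2-one, via dibutylboron Z-enolate 11 (not isolated)
Conditions: Bu2BOTf, i-Pr2NEt, CH2Cl2, −78 to 0 °C; then 10, −78 to 0 °C; pH 7 buffer, MeOH, 30% H2O2, 0 °C
Reagents that add atoms: none
Why: Evans syn aldol: soft enolisation gives Z-enolate 11, which adds through a closed chair transition state with the auxiliary carbonyl turned away from the enolate oxygen, so the benzyl group blocks one face; this sets the α-carbon (future C3) as S in the imide, which becomes R after reduction, with the carbinol syn to it.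

Step 8
Reactants: 12 (S)-3-{(2S,3S)-2-[2-(allyloxy)-5-bromo-3-methoxyphenyl]-3-hydroxy-3-[3-methoxy-4-(triisopropylsilyloxy)phenyl]propanoyl}-4-benzyloxazolidin-2-one
Product: 13 (1S,2R)-2-[2-(allyloxy)-5-bromo-3-methoxyphenyl]-1-[3-methoxy-4-(triisopropylsilyloxy)phenyl]propane-1,3-diol
Conditions: LiBH4, MeOH, THF, 0 °C
Reagents that add atoms: none
Why: Reductive cleavage of the imide: hydride attacks the lithium-chelated exocyclic carbonyl, giving the primary alcohol and releasing auxiliary 6; no stereocentre is touched (the descriptor at the α-carbon changes from S to R only because the priorities change).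

Step 9
Reactants: 13 (1S,2R)-2-[2-(allyloxy)-5-bromo-3-methoxyphenyl]-1-[3-methoxy-4-(triisopropylsilyloxy)phenyl]propane-1,3-diol
Product: 14 (1S,2R)-2-(5-bromo-2-hydroxy-3-methoxyphenyl)-1-[3-methoxy-4-(triisopropylsilyloxy)phenyl]propane-1,3-diol
Conditions: Pd(PPh3)4 (5 mol %), morpholine, THF, rt
Reagents that add atoms: none
Why: Tsuji–Trost-type deallylation: zerovalent palladium ionises the aryl allyl ether to a π-allyl complex that morpholine captures; at room temperature oxidative addition into the electron-rich aryl bromide should not compete, and the neutral conditions leave the benzylic alcohol and silyl ether alone.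

Step 10
Reactants: 14 (1S,2R)-2-(5-bromo-2-hydroxy-3-methoxyphenyl)-1-[3-methoxy-4-(triisopropylsilyloxy)phenyl]propane-1,3-diol
Product: 16 [(2S,3R)-5-bromo-7-methoxy-2-[3-methoxy-4-(triisopropylsilyloxy)phenyl]-2,3-dihydrobenzofuran-3-yl]methanol, via benzylic cation 15 (not isolated)
Conditions: BF3·OEt2 (0.3 equiv), CH2Cl2 (high dilution), −40 to 0 °C; aq. NaHCO3
Reagents that add atoms: none
Why: BF3 binds the benzylic hydroxyl of 14 and assists its departure; the resulting cation 15 is delocalised onto the para silyloxy oxygen of ring A (an O-silylated para-quinone methide), so the carbinol configuration from step 7 is erased. The ortho phenol oxygen of ring B adds to the exocyclic cationic carbon in a 5-exo-trig O-cyclisation, forming O1–C2 and closing the dihydrofuran ring. The closest known reaction type is the acid-mediated dehydrative cyclisation of 1-aryl-2-(2-hydroxyaryl)propane-1,3-diols to trans-2-aryl-3-hydroxymethyl-2,3-dihydrobenzofurans. The new stereocentre C2 is controlled by the auxiliary-derived C3 centre: ring A ends up anti to the C3 hydroxymethyl group, and because the benzylic aryl ether can re-ionise under the conditions, any cis isomer should equilibrate to the more stable trans (2S,3R) compound. The step needs diastereoselectivity only (net retention at C2, which an SN2 closure on the syn diol could not give) and chemoselectivity for the phenol over the primary alcohol; the latter follows from ring size (dihydrofuran against oxetane) and reversibility. Low temperature, dilution and a substoichiometric amount of acid are meant to suppress loss of formaldehyde from 15 and intermolecular capture; the aryl bromide and aryl silyl ether should be inert.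

Step 11
Reactants: 16 [(2S,3R)-5-bromo-7-methoxy-2-[3-methoxy-4-(triisopropylsilyloxy)phenyl]-2,3-dihydrobenzofuran-3-yl]methanol
Product: 17 tert-butyl({(2S,3R)-5-bromo-7-methoxy-2-[3-methoxy-4-(triisopropylsilyloxy)phenyl]-2,3-dihydrobenzofuran-3-yl}methoxy)dimethylsilane
Conditions: TBSCl, imidazole, DMF, rt
Reagents that add atoms: tert-butyldimethylsilyl chloride, CC(C)(C)[Si](C)(C)Cl
Why: Silylation of the only free hydroxyl, so that the aryllithium of the next step is not quenched; the group comes off in the final fluoride step.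

Step 12
Reactants: 17 tert-butyl({(2S,3R)-5-bromo-7-methoxy-2-[3-methoxy-4-(triisopropylsilyloxy)phenyl]-2,3-dihydrobenzofuran-3-yl}methoxy)dimethylsilane
Product: 19 (2S,3R)-3-{[tert-butyl(dimethyl)silyl]oxymethyl}-7-methoxy-2-[3-methoxy-4-(triisopropylsilyloxy)phenyl]-2,3-dihydrobenzofuran-5-carbaldehyde, via aryllithium 18 (not isolated)
Conditions: n-BuLi, THF, −78 °C; then DMF, −78 to 0 °C; aq. NH4Cl
Reagents that add atoms: N,N-dimethylformamide, CN(C)C=O
Why: Bromine–lithium exchange followed by formylation with DMF; at −78 °C exchange should be much faster than deprotonation at C2 or C3, and the hemiaminal salt releases the aldehyde only on work-up.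

Step 13
Reactants: 20 homovanillic acid
Product: 22 2-[3-methoxy-4-(triisopropylsilyloxy)phenyl]acetic acid, via silyl ester 21 (not isolated)
Conditions: TIPSCl (2.3 equiv), imidazole, DMF, rt; then K2CO3, THF/MeOH/H2O, 0 °C; 1 M HCl to pH 3
Reagents that add atoms: triisopropylsilyl chloride, CC(C)[Si](Cl)(C(C)C)C(C)C
Why: Bis-silylation followed by selective hydrolysis of the much more labile silyl ester leaves the aryl silyl ether and gives the ring C acid with its phenol protected in the same way as ring A.

Step 14
Reactants: 22 2-[3-methoxy-4-(triisopropylsilyloxy)phenyl]acetic acid; 6 (S)-4-benzyl-2-oxazolidinone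
Product: 24 (S)-4-benzyl-3-{2-[3-methoxy-4-(triisopropylsilyloxy)phenyl]acetyl}oxazolidin-2-one, via mixed pivalic anhydride 23 (not isolated)
Conditions: PivCl, Et3N, THF, −20 °C; then LiCl, 6, −20 °C to rt
Reagents that add atoms: none
Why: Same mixed-anhydride N-acylation as step 5; the mild amine base leaves the aryl silyl ether intact.

Step 15
Reactants: 24 (S)-4-benzyl-3-{2-[3-methoxy-4-(triisopropylsilyloxy)phenyl]acetyl}oxazolidin-2-one; 19 (2S,3R)-3-{[tert-butyl(dimethyl)silyl]oxymethyl}-7-methoxy-2-[3-methoxy-4-(triisopropylsilyloxy)phenyl]-2,3-dihydrobenzofuran-5-carbaldehyde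
Product: 26 (S)-4-benzyl-3-{(2S,3S)-3-[(2S,3R)-3-{[tert-butyl(dimethyl)silyl]oxymethyl}-7-methoxy-2-[3-methoxy-4-(triisopropylsilyloxy)phenyl]-2,3-dihydrobenzofuran-5-yl]-3-hydroxy-2-[3-methoxy-4-(triisopropylsilyloxy)phenyl]propanoyl}oxazolidin-2-one, via dibutylboron Z-enolate 25 (not isolated)
Conditions: 24 (1.4 equiv), Bu2BOTf, i-Pr2NEt, CH2Cl2, −78 to 0 °C; then 19, −78 to 0 °C; pH 7 buffer, MeOH, 30% H2O2, 0 °C
Reagents that add atoms: none
Why: Second Evans syn aldol: Z-enolate 25 adds to 19 through the same auxiliary-controlled chair transition state, setting C8′ (S in the imide, R after reduction) and C7′ (S) syn; the C2 and C3 centres are too remote to influence the facial choice, and the boron Lewis acid is too mild to ionise the O1–C2 bond.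

Step 16
Reactants: 26 (S)-4-benzyl-3-{(2S,3S)-3-[(2S,3R)-3-{[tert-butyl(dimethyl)silyl]oxymethyl}-7-methoxy-2-[3-methoxy-4-(triisopropylsilyloxy)phenyl]-2,3-dihydrobenzofuran-5-yl]-3-hydroxy-2-[3-methoxy-4-(triisopropylsilyloxy)phenyl]propanoyl}oxazolidin-2-one
Product: 27 (1S,2R)-1-[(2S,3R)-3-{[tert-butyl(dimethyl)silyl]oxymethyl}-7-methoxy-2-[3-methoxy-4-(triisopropylsilyloxy)phenyl]-2,3-dihydrobenzofuran-5-yl]-2-[3-methoxy-4-(triisopropylsilyloxy)phenyl]propane-1,3-diol
Conditions: LiBH4, MeOH, THF, 0 °C
Reagents that add atoms: none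
Why: Reductive removal of the auxiliary as in step 8, turning the acyl carbon into the C9′ primary alcohol; the silyl ethers and the dihydrobenzofuran are inert to borohydride.

Step 17
Reactants: 27 (1S,2R)-1-[(2S,3R)-3-{[tert-butyl(dimethyl)silyl]oxymethyl}-7-methoxy-2-[3-methoxy-4-(triisopropylsilyloxy)phenyl]-2,3-dihydrobenzofuran-5-yl]-2-[3-methoxy-4-(triisopropylsilyloxy)phenyl]propane-1,3-diol
Product: 28 (1S,2R)-1-[(2S,3R)-2-(4-hydroxy-3-methoxyphenyl)-3-(hydroxymethyl)-7-methoxy-2,3-dihydrobenzofuran-5-yl]-2-(4-hydroxy-3-methoxyphenyl)propane-1,3-diol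
Conditions: TBAF (4 equiv), AcOH (4 equiv), THF, 0 °C to rt
Reagents that add atoms: none
Why: Fluoride-mediated global desilylation of the two aryl silyl ethers and the primary silyl ether; the acetic acid buffer keeps the ring A phenoxide concentration low, so the O1–C2 bond should not open through a quinone methide, and no acid strong enough to ionise the C7′ carbinol is present.

## Compound list

1 | 5-bromo-2-hydroxy-3-methoxybenzaldehyde | COc1cc(Br)cc(C=O)c1O | starting material
2 | 2-(allyloxy)-5-bromo-3-methoxybenzaldehyde | COc1cc(Br)cc(C=O)c1OCC=C | intermediate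
3 | 2-(allyloxy)-5-bromo-1-methoxy-3-(2-methoxyvinyl)benzene (E/Z mixture) | COC=Cc1cc(Br)cc(OC)c1OCC=C | intermediate
4 | 2-[2-(allyloxy)-5-bromo-3-methoxyphenyl]acetaldehyde | COc1cc(Br)cc(CC=O)c1OCC=C | intermediate
5 | 2-[2-(allyloxy)-5-bromo-3-methoxyphenyl]acetic acid | COc1cc(Br)cc(CC(=O)O)c1OCC=C | intermediate
6 | (S)-4-benzyl-2-oxazolidinone | O=C1N[C@@H](Cc2ccccc2)CO1 | starting material
7 | 2-[2-(allyloxy)-5-bromo-3-methoxyphenyl]acetic pivalic anhydride | COc1cc(Br)cc(CC(=O)OC(=O)C(C)(C)C)c1OCC=C | intermediate
8 | (S)-3-{2-[2-(allyloxy)-5-bromo-3-methoxyphenyl]acetyl}-4-benzyloxazolidin-2-one | COc1cc(Br)cc(CC(=O)N2[C@@H](Cc3ccccc3)COC2=O)c1OCC=C | intermediate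
9 | vanillin (4-hydroxy-3-methoxybenzaldehyde) | COc1cc(C=O)ccc1O | starting material
10 | 3-methoxy-4-(triisopropylsilyloxy)benzaldehyde | COc1cc(C=O)ccc1O[Si](C(C)C)(C(C)C)C(C)C | intermediate
11 | dibutylboron (Z)-enolate of 8 | CCCCB(CCCC)O/C(=C\c1cc(Br)cc(OC)c1OCC=C)N2[C@@H](Cc3ccccc3)COC2=O | intermediate
12 | (S)-3-{(2S,3S)-2-[2-(allyloxy)-5-bromo-3-methoxyphenyl]-3-hydroxy-3-[3-methoxy-4-(triisopropylsilyloxy)phenyl]propanoyl}-4-benzyloxazolidin-2-one | COc1cc([C@@H](O)[C@@H](C(=O)N2[C@@H](Cc3ccccc3)COC2=O)c4cc(Br)cc(OC)c4OCC=C)ccc1O[Si](C(C)C)(C(C)C)C(C)C | intermediate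
13 | (1S,2R)-2-[2-(allyloxy)-5-bromo-3-methoxyphenyl]-1-[3-methoxy-4-(triisopropylsilyloxy)phenyl]propane-1,3-diol | COc1cc([C@@H](O)[C@@H](CO)c2cc(Br)cc(OC)c2OCC=C)ccc1O[Si](C(C)C)(C(C)C)C(C)C | intermediate
14 | (1S,2R)-2-(5-bromo-2-hydroxy-3-methoxyphenyl)-1-[3-methoxy-4-(triisopropylsilyloxy)phenyl]propane-1,3-diol | COc1cc([C@@H](O)[C@@H](CO)c2cc(Br)cc(OC)c2O)ccc1O[Si](C(C)C)(C(C)C)C(C)C | intermediate
15 | (2R)-2-(5-bromo-2-hydroxy-3-methoxyphenyl)-3-hydroxy-1-[3-methoxy-4-(triisopropylsilyloxy)phenyl]propan-1-ylium (O-silylated para-quinone methide cation) | COc1cc([CH+][C@@H](CO)c2cc(Br)cc(OC)c2O)ccc1O[Si](C(C)C)(C(C)C)C(C)C | intermediate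
16 | [(2S,3R)-5-bromo-7-methoxy-2-[3-methoxy-4-(triisopropylsilyloxy)phenyl]-2,3-dihydrobenzofuran-3-yl]methanol | COc1cc([C@H]2Oc3c(OC)cc(Br)cc3[C@@H]2CO)ccc1O[Si](C(C)C)(C(C)C)C(C)C | intermediate
17 | tert-butyl({(2S,3R)-5-bromo-7-methoxy-2-[3-methoxy-4-(triisopropylsilyloxy)phenyl]-2,3-dihydrobenzofuran-3-yl}methoxy)dimethylsilane | COc1cc([C@H]2Oc3c(OC)cc(Br)cc3[C@@H]2CO[Si](C)(C)C(C)(C)C)ccc1O[Si](C(C)C)(C(C)C)C(C)C | intermediate
18 | 5-lithio derivative of 17 (aryllithium) | COc1cc([C@H]2Oc3c(OC)cc([Li])cc3[C@@H]2CO[Si](C)(C)C(C)(C)C)ccc1O[Si](C(C)C)(C(C)C)C(C)C | intermediate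
19 | (2S,3R)-3-{[tert-butyl(dimethyl)silyl]oxymethyl}-7-methoxy-2-[3-methoxy-4-(triisopropylsilyloxy)phenyl]-2,3-dihydrobenzofuran-5-carbaldehyde | COc1cc([C@H]2Oc3c(OC)cc(C=O)cc3[C@@H]2CO[Si](C)(C)C(C)(C)C)ccc1O[Si](C(C)C)(C(C)C)C(C)C | intermediate
20 | homovanillic acid (4-hydroxy-3-methoxyphenylacetic acid) | COc1cc(CC(=O)O)ccc1O | starting material
21 | triisopropylsilyl 2-[3-methoxy-4-(triisopropylsilyloxy)phenyl]acetate | COc1cc(CC(=O)O[Si](C(C)C)(C(C)C)C(C)C)ccc1O[Si](C(C)C)(C(C)C)C(C)C | intermediate
22 | 2-[3-methoxy-4-(triisopropylsilyloxy)phenyl]acetic acid | COc1cc(CC(=O)O)ccc1O[Si](C(C)C)(C(C)C)C(C)C | intermediate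
23 | 2-[3-methoxy-4-(triisopropylsilyloxy)phenyl]acetic pivalic anhydride | COc1cc(CC(=O)OC(=O)C(C)(C)C)ccc1O[Si](C(C)C)(C(C)C)C(C)C | intermediate
24 | (S)-4-benzyl-3-{2-[3-methoxy-4-(triisopropylsilyloxy)phenyl]acetyl}oxazolidin-2-one | COc1cc(CC(=O)N2[C@@H](Cc3ccccc3)COC2=O)ccc1O[Si](C(C)C)(C(C)C)C(C)C | intermediate
25 | dibutylboron (Z)-enolate of 24 | CCCCB(CCCC)O/C(=C\c1ccc(O[Si](C(C)C)(C(C)C)C(C)C)c(OC)c1)N2[C@@H](Cc3ccccc3)COC2=O | intermediate
26 | (S)-4-benzyl-3-{(2S,3S)-3-[(2S,3R)-3-{[tert-butyl(dimethyl)silyl]oxymethyl}-7-methoxy-2-[3-methoxy-4-(triisopropylsilyloxy)phenyl]-2,3-dihydrobenzofuran-5-yl]-3-hydroxy-2-[3-methoxy-4-(triisopropylsilyloxy)phenyl]propanoyl}oxazolidin-2-one | COc1cc([C@H]2Oc3c(OC)cc([C@@H](O)[C@@H](C(=O)N4[C@@H](Cc5ccccc5)COC4=O)c6ccc(O[Si](C(C)C)(C(C)C)C(C)C)c(OC)c6)cc3[C@@H]2CO[Si](C)(C)C(C)(C)C)ccc1O[Si](C(C)C)(C(C)C)C(C)C | intermediate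
27 | (1S,2R)-1-[(2S,3R)-3-{[tert-butyl(dimethyl)silyl]oxymethyl}-7-methoxy-2-[3-methoxy-4-(triisopropylsilyloxy)phenyl]-2,3-dihydrobenzofuran-5-yl]-2-[3-methoxy-4-(triisopropylsilyloxy)phenyl]propane-1,3-diol | COc1cc([C@H]2Oc3c(OC)cc([C@@H](O)[C@@H](CO)c4ccc(O[Si](C(C)C)(C(C)C)C(C)C)c(OC)c4)cc3[C@@H]2CO[Si](C)(C)C(C)(C)C)ccc1O[Si](C(C)C)(C(C)C)C(C)C | intermediate
28 | (1S,2R)-1-[(2S,3R)-2-(4-hydroxy-3-methoxyphenyl)-3-(hydroxymethyl)-7-methoxy-2,3-dihydrobenzofuran-5-yl]-2-(4-hydroxy-3-methoxyphenyl)propane-1,3-diol | COc1cc([C@H]2Oc3c(OC)cc([C@@H](O)[C@@H](CO)c4ccc(O)c(OC)c4)cc3[C@@H]2CO)ccc1O | target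

## Step count and least certain steps

Total step count: 17. Longest linear sequence: 14 steps (steps 1–5, 7–12 and 15–17, from 1 to 28). Steps 6, 13 and 14 are the side branches.

**Step 10 (key step).**
- What may go wrong: fragmentation of cation 15 with loss of formaldehyde or of a proton to a stilbene; intermolecular capture of the cation by the electron-rich rings; partial loss of the aryl silyl ether; incomplete equilibration to trans.
- Fallback: an anionic quinone-methide closure, setting out from 13 and returning at 16.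
  - Acetylation of both hydroxyls (Ac2O, pyridine, DMAP) should give (1S,2R)-2-[2-(allyloxy)-5-bromo-3-methoxyphenyl]-1-[3-methoxy-4-(triisopropylsilyloxy)phenyl]propane-1,3-diyl diacetate F1.
  - Deallylation as in step 9 gives the phenol diacetate F2.
  - TBAF in THF at 0 °C removes the ring A silyl group; the phenoxide expels the benzylic acetate to form the para-quinone methide F3, and the ring B phenoxide adds to it in a 1,6-fashion. Because the ring A phenoxide can re-open the ring, this should again settle on the trans product, [(2S,3R)-5-bromo-2-(4-hydroxy-3-methoxyphenyl)-7-methoxy-2,3-dihydrobenzofuran-3-yl]methyl acetate F4.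
  - Resilylation (TIPSCl, imidazole) gives the silyl ether acetate F5, and i-Bu2AlH at −78 °C removes the acetate to give 16.

**Step 7.**
- What may go wrong: slow or reversible addition to the deactivated, para-oxygenated aldehyde; erosion of the C3 configuration by retro-aldol and re-addition, or by enolisation of the acidic α-aryl position during work-up.
- Fallback: a titanium-mediated thiazolidinethione aldol (Crimmins-type), setting out from 5 and returning at 13.
  - Coupling of 5 with (S)-4-benzyl-1,3-thiazolidine-2-thione (EDC·HCl, DMAP) gives the N-acyl thiazolidinethione F6.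
  - Its chlorotitanium enolate (TiCl4, i-Pr2NEt, N-methyl-2-pyrrolidinone, CH2Cl2, −78 °C) is more nucleophilic and should add to 10 with the same syn sense, giving adduct F7.
  - NaBH4 in THF/EtOH cleaves the auxiliary directly to 13.

**Step 15.**
- What may go wrong: the same reversibility and incomplete conversion as in step 7, here at the expense of the advanced aldehyde 19; loss of unreacted 19 in the oxidative work-up.
- Fallback: the same change of auxiliary and metal, setting out from 22 and returning at 27.
  - Acid 22 is converted into the N-acyl thiazolidinethione F8 (EDC·HCl, DMAP, (S)-4-benzyl-1,3-thiazolidine-2-thione).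
  - Its preformed, amine-complexed chlorotitanium enolate is added to 19 at −78 °C to give adduct F9; no free TiCl4 should meet the O1–C2 bond.
  - NaBH4 gives 27 without an oxidative work-up.

**Step 12.**
- What may go wrong: protonation of the aryllithium (reduction instead of formylation); butylation by the 1-bromobutane formed; base-induced opening of the dihydrofuran by deprotonation at C3.
- Fallback: cross-coupling and oxidative cleavage, setting out from 17 and returning at 19.
  - Stille coupling with tributyl(vinyl)stannane (Pd(PPh3)4, toluene, 100 °C; neutral, safe for the silyl ethers) gives the 5-vinyl compound F10.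
  - Lemieux–Johnson cleavage (OsO4 cat., NaIO4, 2,6-lutidine, dioxane/H2O) gives 19.

**Step 16.**
- What may go wrong: retro-aldol cleavage of the lithium aldolate under the basic hydride conditions, or hydride attack at the ring carbonyl of the auxiliary.
- Fallback: block the aldolate pathway by silylation, setting out from 26 and returning at 28.
  - TESOTf and 2,6-lutidine give the triethylsilyl ether F11.
  - LiBH4 then gives the primary alcohol F12.
  - The buffered fluoride treatment of step 17 removes all four silyl groups to give 28 directly.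

## Further compounds

F1 | step 10 | (1S,2R)-2-[2-(allyloxy)-5-bromo-3-methoxyphenyl]-1-[3-methoxy-4-(triisopropylsilyloxy)phenyl]propane-1,3-diyl diacetate | COc1cc([C@@H](OC(C)=O)[C@@H](COC(C)=O)c2cc(Br)cc(OC)c2OCC=C)ccc1O[Si](C(C)C)(C(C)C)C(C)C
F2 | step 10 | (1S,2R)-2-(5-bromo-2-hydroxy-3-methoxyphenyl)-1-[3-methoxy-4-(triisopropylsilyloxy)phenyl]propane-1,3-diyl diacetate | COc1cc([C@@H](OC(C)=O)[C@@H](COC(C)=O)c2cc(Br)cc(OC)c2O)ccc1O[Si](C(C)C)(C(C)C)C(C)C
F3 | step 10 | (2R)-2-(5-bromo-2-hydroxy-3-methoxyphenyl)-3-(3-methoxy-4-oxocyclohexa-2,5-dien-1-ylidene)propyl acetate (para-quinone methide) | COC1=CC(=C[C@@H](COC(C)=O)c2cc(Br)cc(OC)c2O)C=CC1=O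
F4 | step 10 | [(2S,3R)-5-bromo-2-(4-hydroxy-3-methoxyphenyl)-7-methoxy-2,3-dihydrobenzofuran-3-yl]methyl acetate | COc1cc([C@H]2Oc3c(OC)cc(Br)cc3[C@@H]2COC(C)=O)ccc1O
F5 | step 10 | [(2S,3R)-5-bromo-7-methoxy-2-[3-methoxy-4-(triisopropylsilyloxy)phenyl]-2,3-dihydrobenzofuran-3-yl]methyl acetate | COc1cc([C@H]2Oc3c(OC)cc(Br)cc3[C@@H]2COC(C)=O)ccc1O[Si](C(C)C)(C(C)C)C(C)C
F6 | step 7 | 2-[2-(allyloxy)-5-bromo-3-methoxyphenyl]-1-[(S)-4-benzyl-2-thioxothiazolidin-3-yl]ethanone | COc1cc(Br)cc(CC(=O)N2[C@@H](Cc3ccccc3)CSC2=S)c1OCC=C
F7 | step 7 | (2S,3S)-2-[2-(allyloxy)-5-bromo-3-methoxyphenyl]-1-[(S)-4-benzyl-2-thioxothiazolidin-3-yl]-3-hydroxy-3-[3-methoxy-4-(triisopropylsilyloxy)phenyl]propan-1-one | COc1cc([C@@H](O)[C@@H](C(=O)N2[C@@H](Cc3ccccc3)CSC2=S)c4cc(Br)cc(OC)c4OCC=C)ccc1O[Si](C(C)C)(C(C)C)C(C)C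
F8 | step 15 | 1-[(S)-4-benzyl-2-thioxothiazolidin-3-yl]-2-[3-methoxy-4-(triisopropylsilyloxy)phenyl]ethanone | COc1cc(CC(=O)N2[C@@H](Cc3ccccc3)CSC2=S)ccc1O[Si](C(C)C)(C(C)C)C(C)C
F9 | step 15 | (2S,3S)-1-[(S)-4-benzyl-2-thioxothiazolidin-3-yl]-3-[(2S,3R)-3-{[tert-butyl(dimethyl)silyl]oxymethyl}-7-methoxy-2-[3-methoxy-4-(triisopropylsilyloxy)phenyl]-2,3-dihydrobenzofuran-5-yl]-3-hydroxy-2-[3-methoxy-4-(triisopropylsilyloxy)phenyl]propan-1-one | COc1cc([C@H]2Oc3c(OC)cc([C@@H](O)[C@@H](C(=O)N4[C@@H](Cc5ccccc5)CSC4=S)c6ccc(O[Si](C(C)C)(C(C)C)C(C)C)c(OC)c6)cc3[C@@H]2CO[Si](C)(C)C(C)(C)C)ccc1O[Si](C(C)C)(C(C)C)C(C)C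
F10 | step 12 | tert-butyl({(2S,3R)-7-methoxy-2-[3-methoxy-4-(triisopropylsilyloxy)phenyl]-5-vinyl-2,3-dihydrobenzofuran-3-yl}methoxy)dimethylsilane | COc1cc([C@H]2Oc3c(OC)cc(C=C)cc3[C@@H]2CO[Si](C)(C)C(C)(C)C)ccc1O[Si](C(C)C)(C(C)C)C(C)C
F11 | step 16 | (S)-4-benzyl-3-{(2S,3S)-3-[(2S,3R)-3-{[tert-butyl(dimethyl)silyl]oxymethyl}-7-methoxy-2-[3-methoxy-4-(triisopropylsilyloxy)phenyl]-2,3-dihydrobenzofuran-5-yl]-2-[3-methoxy-4-(triisopropylsilyloxy)phenyl]-3-(triethylsilyloxy)propanoyl}oxazolidin-2-one | COc1cc([C@H]2Oc3c(OC)cc([C@@H](O[Si](CC)(CC)CC)[C@@H](C(=O)N4[C@@H](Cc5ccccc5)COC4=O)c6ccc(O[Si](C(C)C)(C(C)C)C(C)C)c(OC)c6)cc3[C@@H]2CO[Si](C)(C)C(C)(C)C)ccc1O[Si](C(C)C)(C(C)C)C(C)C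
F12 | step 16 | (2R,3S)-3-[(2S,3R)-3-{[tert-butyl(dimethyl)silyl]oxymethyl}-7-methoxy-2-[3-methoxy-4-(triisopropylsilyloxy)phenyl]-2,3-dihydrobenzofuran-5-yl]-2-[3-methoxy-4-(triisopropylsilyloxy)phenyl]-3-(triethylsilyloxy)propan-1-ol | COc1cc([C@H]2Oc3c(OC)cc([C@@H](O[Si](CC)(CC)CC)[C@@H](CO)c6ccc(O[Si](C(C)C)(C(C)C)C(C)C)c(OC)c6)cc3[C@@H]2CO[Si](C)(C)C(C)(C)C)ccc1O[Si](C(C)C)(C(C)C)C(C)C
A1 | alternative 1 | tert-butyl({(2S,3R)-5-bromo-7-methoxy-2-[3-methoxy-4-(triisopropylsilyloxy)phenyl]-2,3-dihydrobenzofuran-3-yl}methoxy)dimethylsilane (same structure as 17) | COc1cc([C@H]2Oc3c(OC)cc(Br)cc3[C@@H]2CO[Si](C)(C)C(C)(C)C)ccc1O[Si](C(C)C)(C(C)C)C(C)C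
A2 | alternative 1 | 4-bromo-2-[2-(tert-butyldimethylsilyloxy)-1-(p-tolylsulfonyl)ethyl]-6-methoxyphenol (racemic) | Cc1ccc(cc1)S(=O)(=O)C(CO[Si](C)(C)C(C)(C)C)c1cc(Br)cc(OC)c1O
A3 | alternative 1 | 4-bromo-6-[2-(tert-butyldimethylsilyloxy)ethylidene]-2-methoxycyclohexa-2,4-dien-1-one (ortho-quinone methide) | COC1=CC(Br)=CC(=CCO[Si](C)(C)C(C)(C)C)C1=O
A4 | alternative 1 | 1-[3-methoxy-4-(triisopropylsilyloxy)benzyl]-trans-2,5-dimethylthiolan-1-ium trifluoromethanesulfonate (illustrative chiral thiolanium salt, drawn without stereodescriptors; the antipode needed is not predictable) | CC1CCC(C)[S+]1Cc1ccc(O[Si](C(C)C)(C(C)C)C(C)C)c(OC)c1.[O-]S(=O)(=O)C(F)(F)F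
A5 | alternative 2 | methyl (2S,3S)-5-bromo-7-methoxy-2-[3-methoxy-4-(triisopropylsilyloxy)phenyl]-2,3-dihydrobenzofuran-3-carboxylate (trans) | COc1cc([C@H]2Oc3c(OC)cc(Br)cc3[C@@H]2C(=O)OC)ccc1O[Si](C(C)C)(C(C)C)C(C)C
A6 | alternative 2 | methyl 2-{5-bromo-3-methoxy-2-[3-methoxy-4-(triisopropylsilyloxy)benzyloxy]phenyl}-2-diazoacetate | COC(=O)C(=[N+]=[N-])c1cc(Br)cc(OC)c1OCc1ccc(O[Si](C(C)C)(C(C)C)C(C)C)c(OC)c1
A7 | alternative 3 | [(2S,3R)-5-(1,3-dioxolan-2-yl)-7-methoxy-2-[3-methoxy-4-(triisopropylsilyloxy)phenyl]-2,3-dihydrobenzofuran-3-yl]methanol | COc1cc([C@H]2Oc3c(OC)cc(C4OCCO4)cc3[C@@H]2CO)ccc1O[Si](C(C)C)(C(C)C)C(C)C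
A8 | alternative 3 | 2-{3-bromo-5-methoxy-4-[(R)-[3-methoxy-4-(triisopropylsilyloxy)phenyl][(S)-oxiran-2-yl]methoxy]phenyl}-1,3-dioxolane | COc1cc([C@@H](Oc2c(Br)cc(cc2OC)C3OCCO3)[C@@H]4CO4)ccc1O[Si](C(C)C)(C(C)C)C(C)C
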